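**Plan**

- Retrosynthetic cuts: first the eight O–CH2OCH3 bonds; then the flavone pyranone ring at C4a–C4, C4–C3 and O1–C2 (o-iodophenol + CO + aryl acetylene); then the cyclohexene at C3–C4 and C5–C6 (2′-hydroxychalcone + 1-aryl-3-methylbutadiene); finally the enone Cα=Cβ bond and the aryl–dienyl bond.
- Enabling feature: with the cyclohexene numbered C1 (C–CH3), C2 (=CH), C3, C4 (aroyl), C5 (2,4-dihydroxyphenyl), C6 (CH2), C3 is bonded to flavone C6. That carbon is para to the ring oxygen O1 (through C8a) and lies between the C5 and C7 oxygens. Before the pyranone is fused, ring A is therefore a symmetric phloroglucinol ring, and a single free hydroxyl (future O1) with iodine beside it (future C4a) fixes the ring fusion.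
- Forward order: an aryl alkyne, a chalcone and an aryl diene are made from 2,4-dihydroxybenzaldehyde, 2,4-dihydroxyacetophenone/prenyl bromide and phloroglucinol. The cyclohexene is closed first by [4+2] cycloaddition, the phenol para to C3 is unmasked and iodinated, the pyranone ring is closed last, and the acetals are then removed.
- Stereochemistry: C3, C4 and C5 are all set in the Diels–Alder step (trans C4/C5 from the (E)-enone, cis C3/C4 from the endo transition state, absolute sense from a chiral VANOL borate on the 2′-hydroxy ketone) and are spectators afterwards.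

Key step: step 15

**Remarks on the chemistry (assumptions)**

- Names use cyclohex-3-en-1-yl locants; C1, C2, C6 of the names are C4, C3, C5 of the plan numbering, so (1R,2S,6S) in the names equals (3S,4R,5S) in the plan numbering.
- The (R)-VANOL borate is assumed to shield the enone face that leads to the (3S,4R,5S) adduct, by analogy with related 2′-hydroxychalcone cycloadditions. If the opposite sense were found, (S)-VANOL would be used.
- The two positions ortho to the free hydroxyl in 19 are equivalent by rotation about the aryl–C3 bond, so mono-iodination gives one compound.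

**Route**

Step 1
Reactants: 1 2,4-dihydroxybenzaldehyde
Product: 2 2,4-bis(methoxymethoxy)benzaldehyde
Conditions: MOMCl (3 equiv), iPr2NEt (4 equiv), CH2Cl2, 0 °C → rt
Reagents that add atoms: chloromethyl methyl ether, COCCl
Why: Williamson-type O-alkylation of both phenols is routine, and the excess reagent also caps the hydrogen-bonded 2-OH.

Step 2
Reactants: 2 2,4-bis(methoxymethoxy)benzaldehyde
Product: 3 1-ethynyl-2,4-bis(methoxymethoxy)benzene
Conditions: dimethyl (1-diazo-2-oxopropyl)phosphonate, K2CO3, MeOH, 0 °C → rt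
Reagents that add atoms: dimethyl (1-diazo-2-oxopropyl)phosphonate, CC(=O)C(=[N+]=[N-])P(=O)(OC)OC
Why: Ohira–Bestmann (Seyferth–Gilbert) homologation converts an aryl aldehyde into the terminal alkyne under mild carbonate conditions that leave aryl MOM ethers untouched.

Step 3
Reactants: 4 1-(2,4-dihydroxyphenyl)ethanone; 5 1-bromo-3-methylbut-2-ene (prenyl bromide)
Product: 6 1-[2,4-dihydroxy-3-(3-methylbut-2-en-1-yl)phenyl]ethanone
Conditions: KOH (10% aq), 0 °C → rt
Reagents that add atoms: none
Why: C-prenylation of the resorcinol-type phenoxide in aqueous alkali (a protic medium favours C- over O-alkylation) should go mainly to C3 between the two oxygens, with the 5-prenyl and O-prenyl by-products removed by chromatography at this cheap, early stage.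

Step 4
Reactants: 6 1-[2,4-dihydroxy-3-(3-methylbut-2-en-1-yl)phenyl]ethanone
Product: 7 1-[2-hydroxy-4-(methoxymethoxy)-3-(3-methylbut-2-en-1-yl)phenyl]ethanone
Conditions: MOMCl (1.1 equiv), K2CO3, acetone, rt
Reagents that add atoms: chloromethyl methyl ether, COCCl
Why: the 4-OH is the only phenol not hydrogen-bonded to the ketone, so Williamson alkylation with one equivalent of MOMCl under weak base should leave the chelated 2-OH free.

Step 5
Reactants: 7 1-[2-hydroxy-4-(methoxymethoxy)-3-(3-methylbut-2-en-1-yl)phenyl]ethanone; 2 2,4-bis(methoxymethoxy)benzaldehyde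
Product: 8 (2E)-3-[2,4-bis(methoxymethoxy)phenyl]-1-[2-hydroxy-4-(methoxymethoxy)-3-(3-methylbut-2-en-1-yl)phenyl]prop-2-en-1-one
Conditions: KOH, EtOH/H2O, rt
Reagents that add atoms: none
Why: Claisen–Schmidt condensation (aldol addition then E1cB dehydration) of the methyl ketone with the non-enolisable aldehyde gives the thermodynamically preferred (E)-enone, and the MOM ethers and prenyl group are base-stable.

Step 6
Reactants: 9 benzene-1,3,5-triol (phloroglucinol)
Product: 10 3,5-bis(methoxymethoxy)phenol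
Conditions: MOMCl (2 equiv), iPr2NEt, DMF, 0 °C → rt
Reagents that add atoms: chloromethyl methyl ether, COCCl
Why: statistical double O-alkylation of the threefold-symmetric triol should give the bis-ether as the main fraction, separable from the mono-ether (resubmitted) and the tris-ether.

Step 7
Reactants: 10 3,5-bis(methoxymethoxy)phenol
Product: 11 [3,5-bis(methoxymethoxy)phenoxy]tri(propan-2-yl)silane
Conditions: TIPSCl, imidazole, DMF, rt
Reagents that add atoms: chlorotri(propan-2-yl)silane, CC(C)[Si](Cl)(C(C)C)C(C)C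
Why: standard silylation of a phenol installs a bulky ether that withstands butyllithium, directs metalation poorly and is later removed by fluoride without touching MOM ethers.

Step 8
Reactants: 11 [3,5-bis(methoxymethoxy)phenoxy]tri(propan-2-yl)silane
Product: 13 [4-iodo-3,5-bis(methoxymethoxy)phenoxy]tri(propan-2-yl)silane, via 2-lithio arene 12 (not isolated)
Conditions: n-BuLi, THF, 0 °C; then I2, −78 °C → rt
Reagents that add atoms: iodine, II
Why: directed ortho-metalation places lithium on the carbon between the two cooperating MOM ethers (the bulky OTIPS blocks its own ortho positions), and the aryllithium is trapped by iodine.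

Step 9
Reactants: 14 2-methylbut-1-en-3-yne
Product: 15 4,4,5,5-tetramethyl-2-[(1E)-3-methylbuta-1,3-dien-1-yl]-1,3,2-dioxaborolane
Conditions: pinacolborane, Cp2Zr(H)Cl (cat.), Et3N (cat.), neat, 60 °C
Reagents that add atoms: pinacolborane, CC1(C)OBOC1(C)C
Why: zirconocene-catalysed syn-hydroboration of the terminal alkyne gives the (E)-alkenylboronate, the 1,1-disubstituted alkene being much less reactive.

Step 10
Reactants: 13 [4-iodo-3,5-bis(methoxymethoxy)phenoxy]tri(propan-2-yl)silane; 15 4,4,5,5-tetramethyl-2-[(1E)-3-methylbuta-1,3-dien-1-yl]-1,3,2-dioxaborolane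
Product: 16 {3,5-bis(methoxymethoxy)-4-[(1E)-3-methylbuta-1,3-dien-1-yl]phenoxy}tri(propan-2-yl)silane
Conditions: Pd(OAc)2 (cat.), SPhos, K3PO4, THF/H2O, 60 °C
Reagents that add atoms: none
Why: Suzuki–Miyaura coupling with a biarylphosphine ligand accepts the di-ortho-substituted aryl iodide and transfers the dienyl group with retention of the (E)-geometry, while the MOM and TIPS ethers tolerate aqueous phosphate.

Step 11
Reactants: 8 (2E)-3-[2,4-bis(methoxymethoxy)phenyl]-1-[2-hydroxy-4-(methoxymethoxy)-3-(3-methylbut-2-en-1-yl)phenyl]prop-2-en-1-one; 16 {3,5-bis(methoxymethoxy)-4-[(1E)-3-methylbuta-1,3-dien-1-yl]phenoxy}tri(propan-2-yl)silane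
Product: 17 [(1R,2S,6S)-2-{2,6-bis(methoxymethoxy)-4-[tri(propan-2-yl)silyloxy]phenyl}-6-[2,4-bis(methoxymethoxy)phenyl]-4-methylcyclohex-3-en-1-yl][2-hydroxy-4-(methoxymethoxy)-3-(3-methylbut-2-en-1-yl)phenyl]methanone
Conditions: (R)-VANOL, BH3·THF, AcOH, THF, rt, then removal of volatiles; 8, then 16 (2 equiv), 4 Å MS, PhCF3, rt → 40 °C; aq. NaHCO3 work-up
Reagents that add atoms: none
Why: in this chiral-borate-promoted Diels–Alder reaction the 2′-hydroxy ketone of 8 chelates the preformed VANOL borate, which activates the enone and shields one face, so the diene CH2 terminus should bond to the β-carbon with the (E)-geometry giving trans C4/C5, the endo transition state (aroyl under the diene) giving cis C3/C4 and the ligand giving the (3S,4R,5S) absolute configuration, the exo (all-trans) adduct being removed by chromatography.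

Step 12
Reactants: 17 the endo cycloadduct with free 2′-OH
Product: 18 [(1R,2S,6S)-2-{2,6-bis(methoxymethoxy)-4-[tri(propan-2-yl)silyloxy]phenyl}-6-[2,4-bis(methoxymethoxy)phenyl]-4-methylcyclohex-3-en-1-yl][2,4-bis(methoxymethoxy)-3-(3-methylbut-2-en-1-yl)phenyl]methanone
Conditions: NaH (1.1 equiv), DMF, 0 °C; then MOMCl, 0 °C → rt
Reagents that add atoms: chloromethyl methyl ether, COCCl
Why: Williamson etherification of the chelated phenoxide, made with barely more than one equivalent of hydride so that no base remains to enolise the hindered C4 ketone, removes the one nucleophile that could add to the prenyl alkene during the later iodination.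

Step 13
Reactants: 18 the fully MOM-capped silyl ether
Product: 19 [(1R,2S,6S)-6-[2,4-bis(methoxymethoxy)phenyl]-2-[4-hydroxy-2,6-bis(methoxymethoxy)phenyl]-4-methylcyclohex-3-en-1-yl][2,4-bis(methoxymethoxy)-3-(3-methylbut-2-en-1-yl)phenyl]methanone
Conditions: TBAF, AcOH, THF, 0 °C
Reagents that add atoms: none
Why: fluoride cleaves the aryl O–Si bond selectively, acetic acid buffering the phenoxide, while MOM ethers, the ketone and both alkenes are inert.

Step 14
Reactants: 19 the phenol para to the cyclohexenyl carbon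
Product: 20 [(1R,2S,6S)-6-[2,4-bis(methoxymethoxy)phenyl]-2-[4-hydroxy-3-iodo-2,6-bis(methoxymethoxy)phenyl]-4-methylcyclohex-3-en-1-yl][2,4-bis(methoxymethoxy)-3-(3-methylbut-2-en-1-yl)phenyl]methanone
Conditions: I2 (1.0 equiv), NaHCO3, THF/H2O, 0 °C
Reagents that add atoms: iodine, II
Why: electrophilic aromatic iodination through the phenoxide, the only strongly activated ring, occurs ortho to the free hydroxyl, one equivalent of iodine at 0 °C limiting di-iodination while the alkenes, which have no neighbouring nucleophile, should not react.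

Step 15
Reactants: 20 the o-iodophenol; 3 1-ethynyl-2,4-bis(methoxymethoxy)benzene
Product: 22 6-[(1S,5S,6R)-6-[2,4-bis(methoxymethoxy)-3-(3-methylbut-2-en-1-yl)benzoyl]-5-[2,4-bis(methoxymethoxy)phenyl]-3-methylcyclohex-2-en-1-yl]-2-[2,4-bis(methoxymethoxy)phenyl]-5,7-bis(methoxymethoxy)-4H-chromen-4-one, via o-hydroxyaryl ynone 21 (not isolated)
Conditions: PdCl2(dppf) (5 mol %), CO (5 bar), Et2NH/DMF, 80 °C
Reagents that add atoms: carbon monoxide, [C-]#[O+]
Why: Pd(0) inserts into the C–I bond of 20, CO insertion gives the aroylpalladium species, and copper-free, amine-assisted alkynylation with 3 followed by reductive elimination gives ynone 21, forming C4a–C4 and C4–C3. Diethylamine then adds reversibly to the ynone and the adjacent phenoxide forms O1–C2, a 6-endo-dig oxa-Michael closure of the pyranone (equivalently a 6-exo-trig addition–elimination on the β-amino enone), which the secondary amine favours over 5-exo-dig closure to the aurone. The closest known reaction type is the palladium-catalysed carbonylative annulation of o-iodophenols with terminal aryl acetylenes to flavones. No stereocentre is formed, and the three existing ones are remote from the reacting ring and are not enolised by the weak amine base. The step needs carbonylative rather than direct alkynylation, which CO pressure, the absence of copper and the electron-rich hindered aryl–palladium bond should secure. It also needs the 6-linked rather than the 8-linked flavone, which is secured because the iodine lies between the only free hydroxyl of that ring (para to the cyclohexenyl carbon) and a MOM ether.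

Step 16
Reactants: 22 the octakis-MOM flavone
Product: 23 2-(2,4-dihydroxyphenyl)-6-[(1S,5S,6R)-6-[2,4-dihydroxy-3-(3-methylbut-2-en-1-yl)benzoyl]-5-(2,4-dihydroxyphenyl)-3-methylcyclohex-2-en-1-yl]-5,7-dihydroxy-4H-chromen-4-one
Conditions: HCl (ca. 1 M in MeOH), rt → 40 °C
Reagents that add atoms: none
Why: acid-catalysed acetal methanolysis should remove all eight aryl MOM groups as dimethoxymethane, dilute acid and low temperature being chosen so that the prenyl group, the ring alkene and the C4 ketone do not cyclise onto the liberated ortho-phenols and no stereocentre is touched.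

**Compound list**

1 | 2,4-dihydroxybenzaldehyde | O=Cc1ccc(O)cc1O | starting material
2 | 2,4-bis(methoxymethoxy)benzaldehyde | O=Cc1ccc(OCOC)cc1OCOC | intermediate
3 | 1-ethynyl-2,4-bis(methoxymethoxy)benzene | C#Cc1ccc(OCOC)cc1OCOC | intermediate
4 | 1-(2,4-dihydroxyphenyl)ethanone | CC(=O)c1ccc(O)cc1O | starting material
5 | 1-bromo-3-methylbut-2-ene (prenyl bromide) | CC(C)=CCBr | starting material
6 | 1-[2,4-dihydroxy-3-(3-methylbut-2-en-1-yl)phenyl]ethanone | CC(=O)c1ccc(O)c(CC=C(C)C)c1O | intermediate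
7 | 1-[2-hydroxy-4-(methoxymethoxy)-3-(3-methylbut-2-en-1-yl)phenyl]ethanone | CC(=O)c1ccc(OCOC)c(CC=C(C)C)c1O | intermediate
8 | (2E)-3-[2,4-bis(methoxymethoxy)phenyl]-1-[2-hydroxy-4-(methoxymethoxy)-3-(3-methylbut-2-en-1-yl)phenyl]prop-2-en-1-one | CC(C)=CCc1c(OCOC)ccc(C(=O)/C=C/c2ccc(OCOC)cc2OCOC)c1O | intermediate
9 | benzene-1,3,5-triol (phloroglucinol) | Oc1cc(O)cc(O)c1 | starting material
10 | 3,5-bis(methoxymethoxy)phenol | COCOc1cc(O)cc(OCOC)c1 | intermediate
11 | [3,5-bis(methoxymethoxy)phenoxy]tri(propan-2-yl)silane | COCOc1cc(OCOC)cc(O[Si](C(C)C)(C(C)C)C(C)C)c1 | intermediate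
12 | {2,6-bis(methoxymethoxy)-4-[tri(propan-2-yl)silyloxy]phenyl}lithium (formed in the flask) | [Li]c1c(OCOC)cc(O[Si](C(C)C)(C(C)C)C(C)C)cc1OCOC | intermediate
13 | [4-iodo-3,5-bis(methoxymethoxy)phenoxy]tri(propan-2-yl)silane | Ic1c(OCOC)cc(O[Si](C(C)C)(C(C)C)C(C)C)cc1OCOC | intermediate
14 | 2-methylbut-1-en-3-yne | C=C(C)C#C | starting material
15 | 4,4,5,5-tetramethyl-2-[(1E)-3-methylbuta-1,3-dien-1-yl]-1,3,2-dioxaborolane | CC(=C)/C=C/B1OC(C)(C)C(C)(C)O1 | intermediate
16 | {3,5-bis(methoxymethoxy)-4-[(1E)-3-methylbuta-1,3-dien-1-yl]phenoxy}tri(propan-2-yl)silane | CC(=C)/C=C/c1c(OCOC)cc(O[Si](C(C)C)(C(C)C)C(C)C)cc1OCOC | intermediate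
17 | [(1R,2S,6S)-2-{2,6-bis(methoxymethoxy)-4-[tri(propan-2-yl)silyloxy]phenyl}-6-[2,4-bis(methoxymethoxy)phenyl]-4-methylcyclohex-3-en-1-yl][2-hydroxy-4-(methoxymethoxy)-3-(3-methylbut-2-en-1-yl)phenyl]methanone | CC(C)=CCc1c(OCOC)ccc(C(=O)[C@H]2[C@@H](c3c(OCOC)cc(O[Si](C(C)C)(C(C)C)C(C)C)cc3OCOC)C=C(C)C[C@@H]2c2ccc(OCOC)cc2OCOC)c1O | intermediate
18 | [(1R,2S,6S)-2-{2,6-bis(methoxymethoxy)-4-[tri(propan-2-yl)silyloxy]phenyl}-6-[2,4-bis(methoxymethoxy)phenyl]-4-methylcyclohex-3-en-1-yl][2,4-bis(methoxymethoxy)-3-(3-methylbut-2-en-1-yl)phenyl]methanone | CC(C)=CCc1c(OCOC)ccc(C(=O)[C@H]2[C@@H](c3c(OCOC)cc(O[Si](C(C)C)(C(C)C)C(C)C)cc3OCOC)C=C(C)C[C@@H]2c2ccc(OCOC)cc2OCOC)c1OCOC | intermediate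
19 | [(1R,2S,6S)-6-[2,4-bis(methoxymethoxy)phenyl]-2-[4-hydroxy-2,6-bis(methoxymethoxy)phenyl]-4-methylcyclohex-3-en-1-yl][2,4-bis(methoxymethoxy)-3-(3-methylbut-2-en-1-yl)phenyl]methanone | CC(C)=CCc1c(OCOC)ccc(C(=O)[C@H]2[C@@H](c3c(OCOC)cc(O)cc3OCOC)C=C(C)C[C@@H]2c2ccc(OCOC)cc2OCOC)c1OCOC | intermediate
20 | [(1R,2S,6S)-6-[2,4-bis(methoxymethoxy)phenyl]-2-[4-hydroxy-3-iodo-2,6-bis(methoxymethoxy)phenyl]-4-methylcyclohex-3-en-1-yl][2,4-bis(methoxymethoxy)-3-(3-methylbut-2-en-1-yl)phenyl]methanone | CC(C)=CCc1c(OCOC)ccc(C(=O)[C@H]2[C@@H](c3c(OCOC)cc(O)c(I)c3OCOC)C=C(C)C[C@@H]2c2ccc(OCOC)cc2OCOC)c1OCOC | intermediate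
21 | 1-{3-[(1S,5S,6R)-6-[2,4-bis(methoxymethoxy)-3-(3-methylbut-2-en-1-yl)benzoyl]-5-[2,4-bis(methoxymethoxy)phenyl]-3-methylcyclohex-2-en-1-yl]-6-hydroxy-2,4-bis(methoxymethoxy)phenyl}-3-[2,4-bis(methoxymethoxy)phenyl]prop-2-yn-1-one (formed in the flask) | CC(C)=CCc1c(OCOC)ccc(C(=O)[C@H]2[C@@H](c3c(OCOC)cc(O)c(C(=O)C#Cc4ccc(OCOC)cc4OCOC)c3OCOC)C=C(C)C[C@@H]2c2ccc(OCOC)cc2OCOC)c1OCOC | intermediate
22 | 6-[(1S,5S,6R)-6-[2,4-bis(methoxymethoxy)-3-(3-methylbut-2-en-1-yl)benzoyl]-5-[2,4-bis(methoxymethoxy)phenyl]-3-methylcyclohex-2-en-1-yl]-2-[2,4-bis(methoxymethoxy)phenyl]-5,7-bis(methoxymethoxy)-4H-chromen-4-one | CC(C)=CCc1c(OCOC)ccc(C(=O)[C@H]2[C@@H](c3c(OCOC)cc4oc(-c5ccc(OCOC)cc5OCOC)cc(=O)c4c3OCOC)C=C(C)C[C@@H]2c2ccc(OCOC)cc2OCOC)c1OCOC | intermediate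
23 | 2-(2,4-dihydroxyphenyl)-6-[(1S,5S,6R)-6-[2,4-dihydroxy-3-(3-methylbut-2-en-1-yl)benzoyl]-5-(2,4-dihydroxyphenyl)-3-methylcyclohex-2-en-1-yl]-5,7-dihydroxy-4H-chromen-4-one | CC(C)=CCc1c(O)ccc(C(=O)[C@H]2[C@@H](c3c(O)cc4oc(-c5ccc(O)cc5O)cc(=O)c4c3O)C=C(C)C[C@@H]2c2ccc(O)cc2O)c1O | target

**Step count**

Total: 16 steps. Longest linear sequence: 10 steps (9 → 10 → 11 → 13 → 16 → 17 → 18 → 19 → 20 → 22 → 23, i.e. steps 6, 7, 8, 10, 11, 12, 13, 14, 15, 16).

**Steps most likely to fail, with fallbacks**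

1. Step 11 (cycloaddition). Possible failures are poor endo/exo discrimination, insufficient facial selectivity, or slow reaction of the doubly ortho-substituted aryl diene with the bulky borate chelate. The fallback moves stereocontrol to a covalent auxiliary and builds the ketone afterwards. It sets out from aldehyde 2, diene 16 and bromide 5 and rejoins the route at 18.
 - Horner–Wadsworth–Emmons olefination of 2 with diethyl {2-[(4S)-4-benzyl-2-oxo-1,3-oxazolidin-3-yl]-2-oxoethyl}phosphonate (LiCl, iPr2NEt, MeCN) would give (4S)-4-benzyl-3-{(2E)-3-[2,4-bis(methoxymethoxy)phenyl]prop-2-enoyl}-1,3-oxazolidin-2-one F1.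
 - Et2AlCl-promoted Diels–Alder reaction of F1 with 16 (CH2Cl2, −78 → −20 °C) proceeds through the aluminium-chelated s-cis imide. The diene should add endo to the Cα-si face opposite the benzyl group, giving the (3S,4R,5S)-configured N-acyl oxazolidinone cycloadduct F2.
 - LiSEt (EtSH, n-BuLi, THF, 0 °C) would release the auxiliary and give the S-ethyl thioester F3.
 - In parallel, commercial 1,3-bis(methoxymethoxy)benzene (COCOc1cccc(OCOC)c1) would be metalated between its two ethers (n-BuLi, then CuI) and alkylated with 5 to give 1,3-bis(methoxymethoxy)-2-(3-methylbut-2-en-1-yl)benzene F4.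
 - A second ortho-metalation (s-BuLi, TMEDA, −78 °C), B(OMe)3 and aqueous NH4Cl would give [2,4-bis(methoxymethoxy)-3-(3-methylbut-2-en-1-yl)phenyl]boronic acid F5.
 - Liebeskind–Srogl coupling of F3 with F5 (Pd2(dba)3, tri(2-furyl)phosphine, copper(I) thiophene-2-carboxylate, THF, 50 °C) forms the aryl ketone under neutral conditions and delivers 18.

2. Step 15 (carbonylative annulation). Possible failures are direct, non-carbonylative alkynylation followed by closure to a benzofuran, capture of the aroylpalladium species by diethylamine, sluggish oxidative addition at the flanked iodide, or 5-exo closure. The fallback installs the carbonyl carbon without palladium. It sets out from phenol 19 (before iodination) and rejoins the route at 22 through 21.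
 - Magnesium-mediated ortho-formylation of 19 (MgCl2, Et3N, paraformaldehyde, MeCN, reflux) reacts only ortho to the single free hydroxyl and would give the salicylaldehyde F6.
 - Alkyne 3, deprotonated with n-BuLi (2.2 equiv, THF, −78 °C), should add to the aldehyde in preference to the hindered ketone and give the propargylic alcohol F7 (both carbinol epimers are acceptable).
 - MnO2 oxidation would give ynone 21, and Et2NH in EtOH would close it by the same 6-endo oxa-Michael addition to 22.

3. Step 16 (global deprotection). Possible failures are acid-promoted chroman formation from the prenyl phenol, ketalisation of the C4 ketone by the flanking ortho-phenols, or hydration or migration of the ring alkene, all competing with acetal cleavage. The fallback exchanges the protecting groups under non-protic conditions. It sets out from 22 and rejoins the route at 23.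
 - TMSOTf with 2,2′-bipyridyl (CH2Cl2, 0 °C) converts aryl MOM ethers through pyridinium intermediates into aryl silyl ethers and would give the octakis(trimethylsilyl) ether F8.
 - F8 is hydrolysed by water (or K2CO3/MeOH, 0 °C) to 23, so that the free polyphenol never meets a Brønsted acid.

Further compounds
F1 | step 11 | (4S)-4-benzyl-3-{(2E)-3-[2,4-bis(methoxymethoxy)phenyl]prop-2-enoyl}-1,3-oxazolidin-2-one | O=C(/C=C/c1ccc(OCOC)cc1OCOC)N1[C@@H](Cc2ccccc2)COC1=O
F2 | step 11 | (4S)-4-benzyl-3-{[(1R,2S,6S)-2-{2,6-bis(methoxymethoxy)-4-[tri(propan-2-yl)silyloxy]phenyl}-6-[2,4-bis(methoxymethoxy)phenyl]-4-methylcyclohex-3-en-1-yl]carbonyl}-1,3-oxazolidin-2-one | O=C([C@H]1[C@@H](c2c(OCOC)cc(O[Si](C(C)C)(C(C)C)C(C)C)cc2OCOC)C=C(C)C[C@@H]1c1ccc(OCOC)cc1OCOC)N1[C@@H](Cc2ccccc2)COC1=O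
F3 | step 11 | S-ethyl (1R,2S,6S)-2-{2,6-bis(methoxymethoxy)-4-[tri(propan-2-yl)silyloxy]phenyl}-6-[2,4-bis(methoxymethoxy)phenyl]-4-methylcyclohex-3-ene-1-carbothioate | CCSC(=O)[C@H]1[C@@H](c2c(OCOC)cc(O[Si](C(C)C)(C(C)C)C(C)C)cc2OCOC)C=C(C)C[C@@H]1c1ccc(OCOC)cc1OCOC
F4 | step 11 | 1,3-bis(methoxymethoxy)-2-(3-methylbut-2-en-1-yl)benzene | CC(C)=CCc1c(OCOC)cccc1OCOC
F5 | step 11 | [2,4-bis(methoxymethoxy)-3-(3-methylbut-2-en-1-yl)phenyl]boronic acid | CC(C)=CCc1c(OCOC)ccc(B(O)O)c1OCOC
F6 | step 15 | 3-[(1S,5S,6R)-6-[2,4-bis(methoxymethoxy)-3-(3-methylbut-2-en-1-yl)benzoyl]-5-[2,4-bis(methoxymethoxy)phenyl]-3-methylcyclohex-2-en-1-yl]-6-hydroxy-2,4-bis(methoxymethoxy)benzaldehyde | CC(C)=CCc1c(OCOC)ccc(C(=O)[C@H]2[C@@H](c3c(OCOC)cc(O)c(C=O)c3OCOC)C=C(C)C[C@@H]2c2ccc(OCOC)cc2OCOC)c1OCOC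
F7 | step 15 | [(1R,2S,6S)-6-[2,4-bis(methoxymethoxy)phenyl]-2-{4-hydroxy-3-[1-hydroxy-3-(2,4-bis(methoxymethoxy)phenyl)prop-2-yn-1-yl]-2,6-bis(methoxymethoxy)phenyl}-4-methylcyclohex-3-en-1-yl][2,4-bis(methoxymethoxy)-3-(3-methylbut-2-en-1-yl)phenyl]methanone (carbinol epimers) | CC(C)=CCc1c(OCOC)ccc(C(=O)[C@H]2[C@@H](c3c(OCOC)cc(O)c(C(O)C#Cc4ccc(OCOC)cc4OCOC)c3OCOC)C=C(C)C[C@@H]2c2ccc(OCOC)cc2OCOC)c1OCOC
F8 | step 16 | 6-[(1S,5S,6R)-6-[2,4-bis(trimethylsilyloxy)-3-(3-methylbut-2-en-1-yl)benzoyl]-5-[2,4-bis(trimethylsilyloxy)phenyl]-3-methylcyclohex-2-en-1-yl]-2-[2,4-bis(trimethylsilyloxy)phenyl]-5,7-bis(trimethylsilyloxy)-4H-chromen-4-one | CC(C)=CCc1c(O[Si](C)(C)C)ccc(C(=O)[C@H]2[C@@H](c3c(O[Si](C)(C)C)cc4oc(-c5ccc(O[Si](C)(C)C)cc5O[Si](C)(C)C)cc(=O)c4c3O[Si](C)(C)C)C=C(C)C[C@@H]2c2ccc(O[Si](C)(C)C)cc2O[Si](C)(C)C)c1O[Si](C)(C)C
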